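## Retrosynthetic overview

1. The target is reached by removing four O-benzyl groups from a tetra-O-benzyl bisflavonol; the two O-methyl groups (O7 of the rhamnetin half, O3''' of the other half) are carried from the first building blocks.
2. Both pyranone rings C (O1–C2–C3–C4–C4a–C8a in each half) are opened at O1–C2 and C3–OH. This leads back to an unsymmetrical bis(2'-hydroxychalcone); no ring is formed before the twofold Algar–Flynn–Oyamada closure, in which both C rings form together.
3. The bis-chalcone is cut at two bonds around ring B of the rhamnetin half (C1'–C6'): the diaryl ether bond C4'–O and the Cα=Cβ bond (future C3–C2). This gives three components, joined in one flask: a phenolic chalcone (isorhamnetin-type half), 3-(benzyloxy)-4-fluorobenzaldehyde, and the A-ring acetophenone of the rhamnetin half.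
4. Feature used: in both B rings the ether atom (on C4' and C4''') is para to the carbon (C1', C1''') that carries pyranone C2. The formyl carbon that becomes C2 therefore first activates C4'–F for SNAr and then accepts the enolate. Vanillin's formyl carbon is already spent as an enone, so the two different A rings (7-OMe and 7-OH) are placed without any aldehyde protection.
5. The phenolic chalcone comes from vanillin and a bis-benzylated phloroacetophenone; the second acetophenone comes from mono-benzylation of 2',6'-dihydroxy-4'-methoxyacetophenone.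

Key step: step 3

Remark: the target has no stereocentre and no configurationally defined double bond; it is achiral, so no enantiocontrol is needed.
Remark: the bis-benzylated acetophenone of step 2 and the fluoroaldehyde of step 3 are taken as catalogue compounds.

## Route

Step 1
Reactants: 1 1-(2,6-dihydroxy-4-methoxyphenyl)ethan-1-one
Product: 2 1-[2-(benzyloxy)-6-hydroxy-4-methoxyphenyl]ethan-1-one
Conditions: BnBr (1.05 equiv), K2CO3 (1.1 equiv), acetone, reflux
Reagents that add atoms: benzyl bromide, BrCc1ccccc1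
Why: Williamson ether synthesis on a symmetric bis-phenol: the two hydroxyls of 1 are equivalent, and after the first benzylation the remaining one stays hydrogen-bonded to the acetyl carbonyl and is too poor a nucleophile for the small excess of benzyl bromide, so the reaction should stop at the mono-ether (no stereocentre is formed).

Step 2
Reactants: 3 1-[2,4-bis(benzyloxy)-6-hydroxyphenyl]ethan-1-one; 4 vanillin (4-hydroxy-3-methoxybenzaldehyde)
Product: 5 (2E)-1-[2,4-bis(benzyloxy)-6-hydroxyphenyl]-3-(4-hydroxy-3-methoxyphenyl)prop-2-en-1-one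
Conditions: 50% aq KOH (excess), EtOH, rt to 50 °C; then aq HCl
Reagents that add atoms: none
Why: Claisen–Schmidt condensation: the enolate of 3 adds to the formyl group of vanillin and E1cB loss of water gives the conjugated enone with the thermodynamically preferred E geometry, while the 4-OH is left free on purpose because its phenoxide is the nucleophile of step 3 (no stereocentre is formed).

Step 3
Reactants: 5 (2E)-1-[2,4-bis(benzyloxy)-6-hydroxyphenyl]-3-(4-hydroxy-3-methoxyphenyl)prop-2-en-1-one; 6 3-(benzyloxy)-4-fluorobenzaldehyde; 2 1-[2-(benzyloxy)-6-hydroxy-4-methoxyphenyl]ethan-1-one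
Product: 8 (2E)-1-[2-(benzyloxy)-6-hydroxy-4-methoxyphenyl]-3-[3-(benzyloxy)-4-{4-[(1E)-3-[2,4-bis(benzyloxy)-6-hydroxyphenyl]-3-oxoprop-1-en-1-yl]-2-methoxyphenoxy}phenyl]prop-2-en-1-one, via chalcone aldehyde 7 (not isolated)
Conditions: 5, 6 (1.0 equiv), K2CO3 (1.5 equiv), DMSO, 90 °C; then 2 (1.2 equiv), 50% aq KOH, EtOH, rt; aq HCl work-up
Reagents that add atoms: none
Why: Carbonate deprotonates the 4-OH of 5 and the phenoxide adds to C4 of 6 to give a Meisenheimer anion whose charge is delocalised onto the para-formyl oxygen, loss of fluoride gives the doubly ortho-oxygenated diaryl ether 7, and KOH/EtOH then forms the enolate of 2, which adds to that same formyl group before E1cB dehydration gives the second enone. The closest known reaction types are the SNAr synthesis of diaryl ethers from 4-fluorobenzaldehydes and phenoxides and the Claisen–Schmidt condensation, run here as a sequential one-flask process because both are base-mediated. No ring is closed and no stereocentre is formed; the new C=C bond is set E under thermodynamic control. Arylation at O4 rather than O2' of 5 is secured by the chelation of the 2'-OH to the ketone and its two ortho substituents, and hydroxide and ethoxide are absent in the first stage so that the C4–F bond is not hydrolysed. The placement of the two different A rings is secured by the substrates themselves: vanillin's formyl carbon is already bound in the enone of 5, so acetophenone 2 can condense only with the formyl group of 6. Any flavanone formed from the 2'-hydroxychalcone under carbonate is reopened by KOH (retro-oxa-Michael), so the mixture should converge on one bis-chalcone.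

Step 4
Reactants: 8 (2E)-1-[2-(benzyloxy)-6-hydroxy-4-methoxyphenyl]-3-[3-(benzyloxy)-4-{4-[(1E)-3-[2,4-bis(benzyloxy)-6-hydroxyphenyl]-3-oxoprop-1-en-1-yl]-2-methoxyphenoxy}phenyl]prop-2-en-1-one
Product: 10 5-(benzyloxy)-2-[3-(benzyloxy)-4-{4-[5,7-bis(benzyloxy)-3-hydroxy-4-oxo-4H-chromen-2-yl]-2-methoxyphenoxy}phenyl]-3-hydroxy-7-methoxy-4H-chromen-4-one, via bis-dihydroflavonol 9 (not isolated)
Conditions: 30% aq H2O2 (excess), 2 M aq NaOH, MeOH/THF, 0 °C to rt; then aq HCl
Reagents that add atoms: hydrogen peroxide, OO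
Why: Twofold Algar–Flynn–Oyamada reaction: in alkaline hydrogen peroxide each 2'-phenoxide closes onto Cβ (6-endo-trig oxa-Michael) while Cα is hydroxylated by H2O2 to give the trans-3-hydroxyflavanone units of 9, which further peroxide dehydrogenates to the aromatic 3-hydroxy-4-pyranones, so the four transient stereocentres (2,3-trans, racemic) are erased and none remains in 10.

Step 5
Reactants: 10 5-(benzyloxy)-2-[3-(benzyloxy)-4-{4-[5,7-bis(benzyloxy)-3-hydroxy-4-oxo-4H-chromen-2-yl]-2-methoxyphenoxy}phenyl]-3-hydroxy-7-methoxy-4H-chromen-4-one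
Product: 11 3,5-dihydroxy-2-{3-hydroxy-4-[2-methoxy-4-(3,5,7-trihydroxy-4-oxo-4H-chromen-2-yl)phenoxy]phenyl}-7-methoxy-4H-chromen-4-one (target)
Conditions: H2 (1 atm), 10% Pd/C, THF/MeOH, rt
Reagents that add atoms: none
Why: Catalytic hydrogenolysis of the four benzyl ethers should leave the two methyl ethers, the diaryl ether and the flavonol C2=C3 bonds untouched, and its neutral medium avoids a base-induced Smiles-type shift of the aryl group from O4' to the newly freed O3' (no stereocentre is involved).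

## Compound list

1 | 1-(2,6-dihydroxy-4-methoxyphenyl)ethan-1-one (2',6'-dihydroxy-4'-methoxyacetophenone) | CC(=O)c1c(O)cc(OC)cc1O | starting material
2 | 1-[2-(benzyloxy)-6-hydroxy-4-methoxyphenyl]ethan-1-one | CC(=O)c1c(O)cc(OC)cc1OCc1ccccc1 | intermediate
3 | 1-[2,4-bis(benzyloxy)-6-hydroxyphenyl]ethan-1-one | CC(=O)c1c(O)cc(OCc2ccccc2)cc1OCc1ccccc1 | starting material
4 | vanillin (4-hydroxy-3-methoxybenzaldehyde) | COc1cc(C=O)ccc1O | starting material
5 | (2E)-1-[2,4-bis(benzyloxy)-6-hydroxyphenyl]-3-(4-hydroxy-3-methoxyphenyl)prop-2-en-1-one | COc1cc(/C=C/C(=O)c2c(O)cc(OCc3ccccc3)cc2OCc2ccccc2)ccc1O | intermediate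
6 | 3-(benzyloxy)-4-fluorobenzaldehyde | O=Cc1ccc(F)c(OCc2ccccc2)c1 | starting material
7 | 3-(benzyloxy)-4-{4-[(1E)-3-[2,4-bis(benzyloxy)-6-hydroxyphenyl]-3-oxoprop-1-en-1-yl]-2-methoxyphenoxy}benzaldehyde (chalcone aldehyde; formed in the flask in step 3, not isolated) | COc1cc(/C=C/C(=O)c2c(O)cc(OCc3ccccc3)cc2OCc2ccccc2)ccc1Oc1ccc(C=O)cc1OCc1ccccc1 | intermediate
8 | (2E)-1-[2-(benzyloxy)-6-hydroxy-4-methoxyphenyl]-3-[3-(benzyloxy)-4-{4-[(1E)-3-[2,4-bis(benzyloxy)-6-hydroxyphenyl]-3-oxoprop-1-en-1-yl]-2-methoxyphenoxy}phenyl]prop-2-en-1-one | COc1cc(/C=C/C(=O)c2c(O)cc(OCc3ccccc3)cc2OCc2ccccc2)ccc1Oc1ccc(/C=C/C(=O)c2c(O)cc(OC)cc2OCc2ccccc2)cc1OCc1ccccc1 | intermediate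
9 | 5-(benzyloxy)-2-[3-(benzyloxy)-4-{4-[5,7-bis(benzyloxy)-3-hydroxy-4-oxo-3,4-dihydro-2H-chromen-2-yl]-2-methoxyphenoxy}phenyl]-3-hydroxy-7-methoxy-2,3-dihydro-4H-chromen-4-one (bis-dihydroflavonol; 2,3-trans in each ring; formed in the flask in step 4 as a racemic mixture of two diastereomers, the 2R,3R/2R,3R representative is drawn; not isolated) | COc1cc([C@@H]2[C@H](C(=O)c3c(OCc4ccccc4)cc(OCc4ccccc4)cc3O2)O)ccc1Oc1ccc([C@@H]2[C@H](C(=O)c3c(OCc4ccccc4)cc(OC)cc3O2)O)cc1OCc1ccccc1 | intermediate
10 | 5-(benzyloxy)-2-[3-(benzyloxy)-4-{4-[5,7-bis(benzyloxy)-3-hydroxy-4-oxo-4H-chromen-2-yl]-2-methoxyphenoxy}phenyl]-3-hydroxy-7-methoxy-4H-chromen-4-one | COc1cc(OCc2ccccc2)c2c(=O)c(O)c(-c3ccc(Oc4ccc(-c5oc6cc(OCc7ccccc7)cc(OCc7ccccc7)c6c(=O)c5O)cc4OC)c(OCc4ccccc4)c3)oc2c1 | intermediate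
11 | 3,5-dihydroxy-2-{3-hydroxy-4-[2-methoxy-4-(3,5,7-trihydroxy-4-oxo-4H-chromen-2-yl)phenoxy]phenyl}-7-methoxy-4H-chromen-4-one (achiral) | COc1cc(O)c2c(=O)c(O)c(-c3ccc(Oc4ccc(-c5oc6cc(O)cc(O)c6c(=O)c5O)cc4OC)c(O)c3)oc2c1 | target

## Step count and risks

Total step count: 5. Longest linear sequence: 4 steps (step 2, 3, 4, 5; equally step 1, 3, 4, 5).

Steps most likely to fail:

Step 3 (key step). The 2'-hydroxychalcone unit of 5 may close to a flavanone under carbonate at 90 °C, and that flavanone may then undergo aldol reaction at its C3 with the aldehyde. Arylation may also occur in part at O2', or the second condensation may stall in the mixed solvent. The fallback forms the ether before any enone exists and tells the two aldehydes apart by an acetal. It sets out from 4: acetalisation (ethylene glycol, cat. p-TsOH, toluene, Dean–Stark) should give 4-(1,3-dioxolan-2-yl)-2-methoxyphenol F1. SNAr with 6 (K2CO3, DMF, 100 °C) should give 3-(benzyloxy)-4-[4-(1,3-dioxolan-2-yl)-2-methoxyphenoxy]benzaldehyde F2. Claisen–Schmidt condensation with 2 (aq KOH, EtOH) should give (2E)-1-[2-(benzyloxy)-6-hydroxy-4-methoxyphenyl]-3-{3-(benzyloxy)-4-[4-(1,3-dioxolan-2-yl)-2-methoxyphenoxy]phenyl}prop-2-en-1-one F3. Hydrolysis of the acetal (1 M HCl, THF, rt) should give 4-{2-(benzyloxy)-4-[(1E)-3-[2-(benzyloxy)-6-hydroxy-4-methoxyphenyl]-3-oxoprop-1-en-1-yl]phenoxy}-3-methoxybenzaldehyde F4, and a second Claisen–Schmidt condensation with 3 comes back to the route at 8.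

Step 4. Ring closure may take the 5-exo course (attack at Cα) and lead to aurone-type products, which the 6'-benzyloxy groups favour; one of the two halves may also stop at the dihydroflavonol stage. The fallback separates ring closure from the oxygenation of C3. It sets out from 8: iodine-catalysed oxidative cyclisation (cat. I2, DMSO, 120 °C, short reaction time to spare the benzyl ethers) should give the bis-flavone 5-(benzyloxy)-2-[3-(benzyloxy)-4-{4-[5,7-bis(benzyloxy)-4-oxo-4H-chromen-2-yl]-2-methoxyphenoxy}phenyl]-7-methoxy-4H-chromen-4-one F5. Dimethyldioxirane (acetone/CH2Cl2, 0 °C) should epoxidise both C2=C3 bonds to the bis(2,3-epoxyflavanone) F6, and cat. p-TsOH should isomerise both oxiranes to the 3-hydroxy-4-pyranones, which comes back to the route at 10.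

Step 2. Under KOH vanillin is present as its phenoxide, a deactivated electrophile, so the aldol addition may stall while the acetophenone is slowly consumed in side reactions. The fallback masks the phenol during the condensation. It sets out from 4: MOMCl and iPr2NEt in CH2Cl2 should give 3-methoxy-4-(methoxymethoxy)benzaldehyde F7. Claisen–Schmidt condensation with 3 (aq KOH, EtOH) should give (2E)-1-[2,4-bis(benzyloxy)-6-hydroxyphenyl]-3-[3-methoxy-4-(methoxymethoxy)phenyl]prop-2-en-1-one F8, and cleavage of the acetal (HCl, MeOH/THF, 40 °C) comes back to the route at 5.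

Further compounds
F1 | step 3 | 4-(1,3-dioxolan-2-yl)-2-methoxyphenol | COc1cc(C2OCCO2)ccc1O
F2 | step 3 | 3-(benzyloxy)-4-[4-(1,3-dioxolan-2-yl)-2-methoxyphenoxy]benzaldehyde | COc1cc(C2OCCO2)ccc1Oc1ccc(C=O)cc1OCc1ccccc1
F3 | step 3 | (2E)-1-[2-(benzyloxy)-6-hydroxy-4-methoxyphenyl]-3-{3-(benzyloxy)-4-[4-(1,3-dioxolan-2-yl)-2-methoxyphenoxy]phenyl}prop-2-en-1-one | COc1cc(C2OCCO2)ccc1Oc1ccc(/C=C/C(=O)c2c(O)cc(OC)cc2OCc2ccccc2)cc1OCc1ccccc1
F4 | step 3 | 4-{2-(benzyloxy)-4-[(1E)-3-[2-(benzyloxy)-6-hydroxy-4-methoxyphenyl]-3-oxoprop-1-en-1-yl]phenoxy}-3-methoxybenzaldehyde | COc1cc(C=O)ccc1Oc1ccc(/C=C/C(=O)c2c(O)cc(OC)cc2OCc2ccccc2)cc1OCc1ccccc1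
F5 | step 4 | 5-(benzyloxy)-2-[3-(benzyloxy)-4-{4-[5,7-bis(benzyloxy)-4-oxo-4H-chromen-2-yl]-2-methoxyphenoxy}phenyl]-7-methoxy-4H-chromen-4-one | COc1cc(OCc2ccccc2)c2c(=O)cc(-c3ccc(Oc4ccc(-c5cc(=O)c6c(OCc7ccccc7)cc(OCc7ccccc7)cc6o5)cc4OC)c(OCc4ccccc4)c3)oc2c1
F6 | step 4 | bis(2,3-epoxide) of F5, both chromenone C2=C3 bonds converted into cis-fused oxiranes (mixture of stereoisomers, drawn without descriptors) | COc1cc(OCc2ccccc2)c2C(=O)C3OC3(c3ccc(Oc4ccc(C56OC5C(=O)c5c(OCc7ccccc7)cc(OCc7ccccc7)cc5O6)cc4OC)c(OCc4ccccc4)c3)Oc2c1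
F7 | step 2 | 3-methoxy-4-(methoxymethoxy)benzaldehyde | COCOc1ccc(C=O)cc1OC
F8 | step 2 | (2E)-1-[2,4-bis(benzyloxy)-6-hydroxyphenyl]-3-[3-methoxy-4-(methoxymethoxy)phenyl]prop-2-en-1-one | COCOc1ccc(/C=C/C(=O)c2c(O)cc(OCc3ccccc3)cc2OCc2ccccc2)cc1OC
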